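## Structural features

The target is a linear prodelphinidin trimer of three flavan-3-ol units, each a phloroglucinol ring A fused to a dihydropyran ring C that carries a pyrogallol ring B on C2. The upper unit T and the lower unit B are epigallocatechin and the middle unit M is epigallocatechin 3-O-gallate; C4 of T is bonded to C8 of M, and C4 of M to C8 of B. Every unit has the (2R,3R) 2,3-cis arrangement. T and M each carry a third, contiguous stereocentre at C4 whose substituent is trans to the C3 oxygen (4β), which gives eight stereocentres in two C2–C3–C4 triads and one C2–C3 pair. The eighteen free phenols are oxidised easily, above all under base; the interflavan C4–C8 bonds re-ionise under acid; and the single galloyl ester is base-labile and sits on the most hindered of three secondary oxygens. The real difficulty is regiochemical: both interflavan bonds must be 4→8 and not 4→6, and one acyl group must be placed on M alone. The key step uses the fact that ring A of B is a 1,3,5-trioxygenated benzene whose carbons C8a, C8, C7, C6, C5 and C4a map onto C1–C6 of a 3,5-dioxo ester, with C4 of M on C8 (chain C2) and the C4–C3–C2 arm of ring C on C4a (chain C6).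

## Logic of the disconnections

**25 ⇒ 24.** The nineteen O–benzyl bonds are cut. One neutral, reductive deprotection at the end spares the acid-labile interflavan bonds, the ester and the oxidisable phenols, and all earlier work is done on air-stable ethers. The forward step must cleave every benzyl ether, including the one secondary alkyl benzyl ether, without touching the ester.

**24 ⇒ 23 + 3.** The C4(T)–C8(M) bond is cut. It is the last C–C bond, and it joins a dimer to a monomer that comes from the natural flavanol in two steps. The forward step needs a C4 cation that attacks C8 of the upper ring of 23 from the β face, and not C6 of either unit, and it must outrun self-condensation of 3.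

**23 ⇒ 21 + 22, 21 ⇒ 20, 20 ⇒ 19.** The ester C–O bond, one Si–O bond and one phenolic O–benzyl bond are cut. The galloyl ester cannot pass through the strongly basic ring-forming step, so a silyl ether marks its place until the base chemistry is over. The forward steps must cap the last phenol first and then acylate a hindered axial alcohol.

**19 ⇒ 18 ⇒ 17.** The O1–C2 bond of ring C of the lower unit and one Si–O bond are cut. Only one phenol is ortho to the side chain, so closure there fixes the 4→8 pattern, and an SN2 closure with inversion turns an anti diol into the 2,3-cis ring. Ring C and both its stereocentres thus come from an open chain. The forward step demands clean inversion at an electron-rich benzylic carbon and selective removal of a triethylsilyl ether beside a tert-butyldimethylsilyl ether.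

**17 ⇒ 15.** The C4a–C8a bond of ring A is cut, which opens the arene to a nine-carbon keto ester whose C5 oxygen is already benzylated. This replaces a regiochemically ambiguous arylation of a phloroglucinol by a ring synthesis in which every oxygen arrives differentiated. The forward step demands that the γ-carbon C6 of a dianion acylate the ester carbon.

**15 ⇒ 13 + 4.** The bond between C2 of the chain and C4 of M is cut. The flavan C4 cation is easily formed and the β-keto ester carbon is the natural nucleophile; the C3 silyloxy group directs attack to the β face. The forward step must go through C2 and not C4 of the nucleophile, and the silyl ethers and the enol ether must survive the Lewis acid.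

**13 ⇒ 12 ⇒ 11 ⇒ 10.** The C2–C3 bond (acyl substitution by a two-carbon ester enolate), the C5–O bond (conjugate addition of the benzyl donor to an alkyne) and the C3–C4 bond (acylation of an acetylide) are cut. Bringing the benzyloxy group in by addition to an alkyne fixes the enol ether on C5 without ambiguity. O-alkylation of a 3,5-diketo ester would have two enolisable carbonyls to choose from and would compete with closure to a 4-hydroxypyranone. The forward sequence must give the E enol ether, in which C3 and C6 are cis.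

**10 ⇒ 9 ⇒ 8.** One O–benzyl bond and the C6–C7 bond are cut, the latter as the opening of a terminal epoxide by a propargyl nucleophile. The forward steps need attack at the terminal epoxide carbon and a benzylation that does not let the neighbouring silyl group migrate.

**8 ⇒ 7 ⇒ 6 ⇒ 5.** One Si–O bond, the two epoxide C–O bonds and the aryl carbinol–vinyl C–C bond are cut. A kinetic resolution by epoxidation sets both stereocentres of the lower unit at once in the anti relationship. The price is that at most half of 6 is used.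

**4 ⇒ 3 ⇒ 2 ⇒ 1.** One Si–O bond, the C4–O bond and five phenolic O–benzyl bonds are cut. One oxidised flavan serves twice: 3 is the electrophile for T and 4 the electrophile for M. The forward oxidation must place the C4 alkoxy group trans to the C3 oxygen.

## Other disconnections considered

**Alternative 1:** The cut runs through C3–C4 and O1–C2 of ring C of the middle unit, so that M is assembled on C8 of an intact lower unit. In the forward step the diaryl carbinol A1 is dehydrated to an o-quinone methide, the prolinol-derived enamine of 2-(4-methoxybenzyloxy)acetaldehyde A2 adds to the exocyclic carbon, and hemiacetal formation gives the 3,4-trans lactol A3.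
- In favour: additions of aldehyde enamines to o-quinone methides are an established reaction type, the catalyst sets C3 and C4, and the lower unit comes from the natural flavanol.
- Against: A3 has no ring B on C2, so an aryl group must still be introduced at the lactol carbon with the cis relationship to C3, which needs at least three further steps. The quinone methide carbon is flanked by two ortho-disubstituted arenes. The catalyst has to override the stereocentres of the lower unit. The 4-methoxybenzyl ether has to be removed oxidatively beside oxidisable flavan C4–H bonds. The upper unit still has to be attached by the same cationic coupling as in the chosen plan.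
- Comparison: on structure the two plans are equal, since each builds exactly one flavan unit from scratch. On mechanism Alternative 1 is the better, because its key step is a known, catalyst-controlled reaction whereas step 13 is without direct precedent. On step economy the chosen plan is better, because its ring closure delivers a chain that already carries ring B and both stereocentres of the new unit.

**Alternative 2:** The cut removes three bonds of ring A of the middle unit (C8–C8a, C6–C7, C4a–C8a). In the forward step the cyclobutenone A4 is heated with the siloxyalkyne A5, and the cascade of ring opening, [2+2] addition, ring opening and 6π closure gives the phenol A6, free only at C8a, with T on C8 and the cinnamyl chain on C4a.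
- In favour: the benzannulation is a known thermal, neutral reaction with built-in regiochemistry, and it fixes the T–M bond as 4→8 by construction. On this point it is better than the chosen plan, which leaves that bond to the innate C8 preference of a late cationic coupling.
- Against: A5 is a sensitive ynol ether on a secondary benzylic carbon next to an oxygen-bearing carbon, and A4 is a 4-substituted 3-alkoxycyclobutenone that is itself laborious. A6 carries only an alkene, so both stereocentres of ring C of M and the cis relationship must still be installed. After that C4 of M has to be oxidised and coupled with the lower unit in a molecule that already contains a second flavan, and the galloyl group must be placed.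
- Comparison: both plans make a phloroglucinol ring de novo and use the single free phenol ortho to the chain to close ring C, so on structure they are equal in idea. On mechanism Alternative 2 has the precedent on its side. On step economy the chosen plan is shorter after the key step, because its chain already holds the two stereocentres and the remaining interflavan bond is made with a two-step electrophile.

**Alternative 3:** The cut runs through O1–C2 and C3–C4 of ring C of the lower unit. In the forward step the salicyl alcohol A7 on the M-bearing ring is converted into an o-quinone methide, which adds suprafacially to the Z-alkenylboronate A8 and gives the 2,3-cis boronate A9; oxidation of the C–B bond with retention would then give the C3 alcohol.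
- In favour: the step is convergent, and the cis relationship follows from the alkene geometry without an SN2 reaction at an ionisable benzylic carbon. On this point it is better than step 15 of the chosen plan. The middle unit can be carried with its galloyl ester in place, which saves the silyl/galloyl exchange.
- Against: nothing close to the new centres controls the absolute sense at C2 and C3. The M unit on C8 is remote from the reacting face, so a mixture with the diastereomer that has the enantiomeric lower unit is to be expected. A Z-alkenylboronate is a hindered, weakly nucleophilic partner for an electron-poor heterodiene and may isomerise. The galloyl ester must survive quinone methide generation and the alkaline oxidation. A7 needs a phloroglucinol with the same differentiation of oxygens that the chosen plan obtains from its ring synthesis.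
- Comparison: on step economy after the key step Alternative 3 is the equal or the better of the chosen plan. On stereocontrol the chosen plan is better, because both centres of the lower unit are fixed before the ring is made. On mechanism both key steps are untested on this substrate class.

Key step: step 13

Remark on the chemistry: the open-chain precursor needs nine chain carbons (C1–C6 for ring A, C7–C9 for C4, C3 and C2 of ring C), so it is a 3-oxonon-4-enoate with the protected diol on C8 and C9; an oct-4-enoate with the diol on C7 and C8 would lack C4 of ring C.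

## Route

Step 1
Reactants: 1 (−)-epigallocatechin
Product: 2 5,7,3',4',5'-penta-O-benzyl-(−)-epigallocatechin
Conditions: BnBr (5.5 equiv), K2CO3, DMF, 0 °C → rt, argon
Reagents that add atoms: benzyl bromide, BrCc1ccccc1
Why: Williamson etherification; carbonate deprotonates the five phenols but not the C3 alcohol, and low temperature with exclusion of air limits oxidation and C2 epimerisation of the pyrogallol unit.

Step 2
Reactants: 2 5,7,3',4',5'-penta-O-benzyl-(−)-epigallocatechin
Product: 3 4β-(2-ethoxyethoxy)-5,7,3',4',5'-penta-O-benzyl-(−)-epigallocatechin (alkoxy group trans to the C3 hydroxyl)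
Conditions: DDQ (2 equiv), EtOCH2CH2OH (5 equiv), CH2Cl2, rt
Reagents that add atoms: 2-ethoxyethanol, CCOCCO
Why: Benzylic oxidation by hydride abstraction: DDQ ionises the C4–H bond that is ortho and para to the ring A oxygens, and the alcohol captures the cation on the face opposite to the axial C3 hydroxyl and the C2 aryl group, which sets C4 as 4β under substrate control.

Step 3
Reactants: 3 4β-(2-ethoxyethoxy)-5,7,3',4',5'-penta-O-benzyl-(−)-epigallocatechin
Product: 4 3-O-(tert-butyldimethylsilyl)-4β-(2-ethoxyethoxy)-5,7,3',4',5'-penta-O-benzyl-(−)-epigallocatechin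
Conditions: TBSCl, imidazole, DMF, rt → 40 °C
Reagents that add atoms: tert-butyldimethylsilyl chloride, CC(C)(C)[Si](C)(C)Cl
Why: Silylation of the secondary alcohol under conditions free of Lewis acid, so that the ionisable C4 ether stays intact; the silyl ether marks the oxygen that later takes the galloyl group and shields the α face of C4.

Step 4
Reactants: 5 3,4,5-tris(benzyloxy)benzaldehyde
Product: 6 rac-1-[3,4,5-tris(benzyloxy)phenyl]prop-2-en-1-ol
Conditions: CH2=CHMgBr, THF, −78 → 0 °C; aq NH4Cl
Reagents that add atoms: vinylmagnesium bromide, C=C[Mg]Br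
Why: Grignard 1,2-addition to a non-enolisable aldehyde; the racemate is accepted because the next step resolves it.

Step 5
Reactants: 6 rac-1-[3,4,5-tris(benzyloxy)phenyl]prop-2-en-1-ol
Product: 7 (S)-[(R)-oxiran-2-yl][3,4,5-tris(benzyloxy)phenyl]methanol (erythro epoxy alcohol)
Conditions: Ti(OiPr)4 (0.15 equiv), L-(+)-DIPT (0.2 equiv), t-BuOOH (0.6 equiv), 4 Å MS, CH2Cl2, −20 °C
Reagents that add atoms: tert-butyl hydroperoxide, CC(C)(C)OO
Why: Sharpless kinetic resolution: with L-(+)-tartrate the (R)-enantiomer of 6 should be epoxidised much faster than the (S)-enantiomer and should give the erythro (anti) epoxy alcohol, so the reagent sets the oxirane centre and selects the carbinol centre. At most half of 6 can be converted, and the unreacted (S)-alcohol is removed by chromatography.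

Step 6
Reactants: 7 (S)-[(R)-oxiran-2-yl][3,4,5-tris(benzyloxy)phenyl]methanol
Product: 8 triethyl{(S)-[(R)-oxiran-2-yl][3,4,5-tris(benzyloxy)phenyl]methoxy}silane
Conditions: TESCl, imidazole, CH2Cl2, 0 °C
Reagents that add atoms: triethylsilyl chloride, CC[Si](Cl)(CC)CC
Why: Silylation under weakly basic conditions, which avoids Payne rearrangement of the epoxy alcohol; the triethylsilyl group can later be removed beside the tert-butyldimethylsilyl ether.

Step 7
Reactants: 8 triethyl{(S)-[(R)-oxiran-2-yl][3,4,5-tris(benzyloxy)phenyl]methoxy}silane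
Product: 9 (1S,2R)-1-(triethylsilyloxy)-1-[3,4,5-tris(benzyloxy)phenyl]hex-5-yn-2-ol
Conditions: HC≡CCH2MgBr (from propargyl bromide, Mg, cat. HgCl2, Et2O), Et2O, −78 → −20 °C; aq NH4Cl at −20 °C
Reagents that add atoms: propargylmagnesium bromide, C#CC[Mg]Br (made in the flask from propargyl bromide, C#CCBr, and Mg)
Why: SN2 opening of the epoxide at its unhindered terminal carbon by the allenyl/propargyl Grignard reagent, which reacts through its γ-carbon and gives the terminal alkyne; neither stereocentre is touched, and a cold quench limits silyl migration to the new alkoxide.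

Step 8
Reactants: 9 (1S,2R)-1-(triethylsilyloxy)-1-[3,4,5-tris(benzyloxy)phenyl]hex-5-yn-2-ol
Product: 10 {[(1S,2R)-2-(benzyloxy)-1-[3,4,5-tris(benzyloxy)phenyl]hex-5-yn-1-yl]oxy}triethylsilane
Conditions: 2-benzyloxy-1-methylpyridinium triflate (2 equiv), MgO, PhCF3, 85 °C
Reagents that add atoms: 2-benzyloxy-1-methylpyridinium triflate, C[n+]1ccccc1OCc1ccccc1.[O-]S(=O)(=O)C(F)(F)F
Why: Benzyl transfer from the pyridinium salt under neutral, buffered conditions; a base-mediated Williamson reaction is avoided because an alkoxide next to the silyl ether would allow 1,2-silyl migration and benzylation of the wrong oxygen.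

Step 9
Reactants: 10 {[(1S,2R)-2-(benzyloxy)-1-[3,4,5-tris(benzyloxy)phenyl]hex-5-yn-1-yl]oxy}triethylsilane
Product: 11 (6R,7S)-6-(benzyloxy)-N-methoxy-N-methyl-7-(triethylsilyloxy)-7-[3,4,5-tris(benzyloxy)phenyl]hept-2-ynamide
Conditions: n-BuLi (1.05 equiv), THF, −78 °C; then ClC(O)N(OMe)Me, −78 → 0 °C
Reagents that add atoms: N-methoxy-N-methylcarbamoyl chloride, CON(C)C(Cl)=O
Why: Deprotonation of the terminal alkyne and acylation of the lithium acetylide by the carbamoyl chloride, which is far more electrophilic than the alkynyl Weinreb amide it produces.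

Step 10
Reactants: 11 (6R,7S)-6-(benzyloxy)-N-methoxy-N-methyl-7-(triethylsilyloxy)-7-[3,4,5-tris(benzyloxy)phenyl]hept-2-ynamide
Product: 12 (2E,6R,7S)-3,6-bis(benzyloxy)-N-methoxy-N-methyl-7-(triethylsilyloxy)-7-[3,4,5-tris(benzyloxy)phenyl]hept-2-enamide
Conditions: BnOH (3 equiv), PMe3 (0.2 equiv), CH2Cl2, rt
Reagents that add atoms: benzyl alcohol, OCc1ccccc1
Why: Phosphine-catalysed conjugate addition (oxa-Michael) of an alcohol to an activated alkyne: the phosphine–alkyne zwitterion generates benzyloxide, which adds to the β-carbon, the carbon that becomes C5. The E isomer (alkoxy trans to carbonyl) is the favoured one and is the geometry that the ring closure needs.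

Step 11
Reactants: 12 (2E,6R,7S)-3,6-bis(benzyloxy)-N-methoxy-N-methyl-7-(triethylsilyloxy)-7-[3,4,5-tris(benzyloxy)phenyl]hept-2-enamide
Product: 13 methyl (4E,8R,9S)-5,8-bis(benzyloxy)-3-oxo-9-(triethylsilyloxy)-9-[3,4,5-tris(benzyloxy)phenyl]non-4-enoate
Conditions: MeOAc (3 equiv), LiN(iPr)2 (3 equiv), THF, −78 °C; then 12, −78 → −20 °C; aq NH4Cl
Reagents that add atoms: methyl acetate, COC(C)=O
Why: Crossed Claisen condensation: the lithium enolate of methyl acetate adds to the Weinreb amide, whose chelated tetrahedral adduct collapses only on work-up, so over-addition is excluded; displacement of the benzyloxy group is disfavoured at the fully substituted β-carbon.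

Step 12
Reactants: 13 methyl (4E,8R,9S)-5,8-bis(benzyloxy)-3-oxo-9-(triethylsilyloxy)-9-[3,4,5-tris(benzyloxy)phenyl]non-4-enoate; 4 3-O-(tert-butyldimethylsilyl)-4β-(2-ethoxyethoxy)-5,7,3',4',5'-penta-O-benzyl-(−)-epigallocatechin
Product: 15 methyl (4E,8R,9S)-5,8-bis(benzyloxy)-3-oxo-2-[5,7,3',4',5'-penta-O-benzyl-3-O-(tert-butyldimethylsilyl)epigallocatechin-4β-yl]-9-(triethylsilyloxy)-9-[3,4,5-tris(benzyloxy)phenyl]non-4-enoate (both C2 epimers), via trimethylsilyl dienol ether 14 (not isolated)
Conditions: i-Pr2NEt (1.2 equiv), Me3SiOTf (1.5 equiv), CH2Cl2, −78 °C; then 4 (1.2 equiv), −78 → −40 °C; aq NaHCO3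
Reagents that add atoms: none
Why: Mukaiyama-type alkylation: soft enolisation gives the silyl dienol ether 14, the excess silyl triflate ionises the C4 ether of 4, and 14 attacks the flavan C4 cation through C2, the terminus of the 1-alkoxy-3-silyloxydiene that lies β to the silyloxy group. Attack anti to the C3 silyloxy and C2 aryl groups should give the 4β (3,4-trans) product; the new centre at C2 of the chain is not controlled and need not be, because it becomes aromatic in step 13.

Step 13
Reactants: 15 methyl (4E,8R,9S)-5,8-bis(benzyloxy)-3-oxo-2-[5,7,3',4',5'-penta-O-benzyl-3-O-(tert-butyldimethylsilyl)epigallocatechin-4β-yl]-9-(triethylsilyloxy)-9-[3,4,5-tris(benzyloxy)phenyl]non-4-enoate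
Product: 17 5-(benzyloxy)-4-[(2R,3S)-2-(benzyloxy)-3-(triethylsilyloxy)-3-[3,4,5-tris(benzyloxy)phenyl]propyl]-2-[5,7,3',4',5'-penta-O-benzyl-3-O-(tert-butyldimethylsilyl)epigallocatechin-4β-yl]benzene-1,3-diol, via cyclohexenedione 16 (not isolated)
Conditions: LiN(SiMe3)2 (4 equiv), THF, −78 → 40 °C, argon; aq NH4Cl
Reagents that add atoms: none
Why: Proposed new method: the base first removes the C2 proton of the β-keto ester and then, in equilibrium, a C6 proton that is γ to the C3 carbonyl through the C4=C5 enol ether, which gives an extended dienolate whose C4–C5 bond can rotate into the reactive geometry. C6 then adds to the ester carbonyl C1 in a 6-(enolendo)-exo-trig Dieckmann closure that forms the C4a–C8a bond, methoxide is expelled, and two enolisations of the cyclohexenedione 16 give the aromatic bis-phenoxide. The closest known reaction type is the base-mediated Claisen cyclisation of 3,5-dioxo- and 3,5,7-trioxoalkanoates to phloroglucinols; new here are the O-benzyl enol ether in place of the C5 ketone and the bulky substituent on C2. No stereocentre is formed, and the only epimerisable centre, C2 of the chain, becomes an sp2 ring carbon. The step needs C-acylation through C6: attack through C4 would give a four-membered ring and attack through the C3 enolate oxygen a strained four-membered enol lactone, so ring size enforces the selectivity. The usual escape of 3,5-dioxo esters into 4-hydroxypyranones is closed because the C5 oxygen is benzylated. The same benzyl group decides the later regiochemistry: C5 arrives as an ether, C7 and C8a as phenols, and only the C8a phenol is ortho to the side chain.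

Step 14
Reactants: 17 5-(benzyloxy)-4-[(2R,3S)-2-(benzyloxy)-3-(triethylsilyloxy)-3-[3,4,5-tris(benzyloxy)phenyl]propyl]-2-[5,7,3',4',5'-penta-O-benzyl-3-O-(tert-butyldimethylsilyl)epigallocatechin-4β-yl]benzene-1,3-diol
Product: 18 5-(benzyloxy)-4-[(2R,3S)-2-(benzyloxy)-3-hydroxy-3-[3,4,5-tris(benzyloxy)phenyl]propyl]-2-[5,7,3',4',5'-penta-O-benzyl-3-O-(tert-butyldimethylsilyl)epigallocatechin-4β-yl]benzene-1,3-diol
Conditions: HF·pyridine, pyridine, THF, 0 °C
Reagents that add atoms: none
Why: Fluoride cleaves the triethylsilyl ether much faster than the hindered secondary tert-butyldimethylsilyl ether; buffered fluoride is preferred to protic acid, which would ionise the electron-rich benzylic C–O bond.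

Step 15
Reactants: 18 5-(benzyloxy)-4-[(2R,3S)-2-(benzyloxy)-3-hydroxy-3-[3,4,5-tris(benzyloxy)phenyl]propyl]-2-[5,7,3',4',5'-penta-O-benzyl-3-O-(tert-butyldimethylsilyl)epigallocatechin-4β-yl]benzene-1,3-diol
Product: 19 3,5,3',4',5'-penta-O-benzyl-8-[5,7,3',4',5'-penta-O-benzyl-3-O-(tert-butyldimethylsilyl)epigallocatechin-4β-yl]epigallocatechin (M–B dimer, 7-OH of the lower unit free)
Conditions: PPh3, DIAD, toluene/THF, −20 → 0 °C
Reagents that add atoms: none
Why: Intramolecular Mitsunobu etherification: the benzylic alcohol is activated as its alkoxyphosphonium ion and displaced by the C8a phenol in a 6-exo-tet SN2 closure. Inversion at C2 turns the anti diol into the 2,3-cis chroman, and the C7 phenol cannot reach the carbinol carbon.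

Step 16
Reactants: 19 3,5,3',4',5'-penta-O-benzyl-8-[5,7,3',4',5'-penta-O-benzyl-3-O-(tert-butyldimethylsilyl)epigallocatechin-4β-yl]epigallocatechin
Product: 20 3,5,7,3',4',5'-hexa-O-benzyl-8-[5,7,3',4',5'-penta-O-benzyl-3-O-(tert-butyldimethylsilyl)epigallocatechin-4β-yl]epigallocatechin
Conditions: BnBr, K2CO3, Bu4NI (cat.), DMF, rt → 40 °C
Reagents that add atoms: benzyl bromide, BrCc1ccccc1
Why: Williamson etherification of the one remaining phenol, which would otherwise be acylated in step 18 and would activate the lower ring in step 19.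

Step 17
Reactants: 20 3,5,7,3',4',5'-hexa-O-benzyl-8-[5,7,3',4',5'-penta-O-benzyl-3-O-(tert-butyldimethylsilyl)epigallocatechin-4β-yl]epigallocatechin
Product: 21 3,5,7,3',4',5'-hexa-O-benzyl-8-[5,7,3',4',5'-penta-O-benzylepigallocatechin-4β-yl]epigallocatechin (3-OH of the upper unit free)
Conditions: Bu4NF, THF, rt → 40 °C
Reagents that add atoms: none
Why: Fluoride cleavage of the hindered silyl ether; no ester or free phenol is present at this stage, so the basic fluoride is harmless.

Step 18
Reactants: 21 3,5,7,3',4',5'-hexa-O-benzyl-8-[5,7,3',4',5'-penta-O-benzylepigallocatechin-4β-yl]epigallocatechin; 22 3,4,5-tris(benzyloxy)benzoic acid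
Product: 23 3,5,7,3',4',5'-hexa-O-benzyl-8-{5,7,3',4',5'-penta-O-benzyl-3-O-[3,4,5-tris(benzyloxy)benzoyl]epigallocatechin-4β-yl}epigallocatechin
Conditions: 22 (3 equiv), DCC, DMAP, CH2Cl2, rt
Reagents that add atoms: none
Why: Steglich esterification: the acylpyridinium ion formed with DMAP acylates the hindered axial alcohol, which is the only free hydroxyl in 21.

Step 19
Reactants: 23 3,5,7,3',4',5'-hexa-O-benzyl-8-{5,7,3',4',5'-penta-O-benzyl-3-O-[3,4,5-tris(benzyloxy)benzoyl]epigallocatechin-4β-yl}epigallocatechin; 3 4β-(2-ethoxyethoxy)-5,7,3',4',5'-penta-O-benzyl-(−)-epigallocatechin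
Product: 24 5,7,3',4',5'-penta-O-benzylepigallocatechin-(4β→8)-5,7,3',4',5'-penta-O-benzyl-3-O-[3,4,5-tris(benzyloxy)benzoyl]epigallocatechin-(4β→8)-3,5,7,3',4',5'-hexa-O-benzylepigallocatechin
Conditions: 23 (1.5 equiv), 3 (1.0 equiv), Me3SiOTf (0.3 equiv), CH2Cl2, −78 → −30 °C; Et3N, then aq NaHCO3
Reagents that add atoms: none
Why: Lewis-acid-promoted Friedel–Crafts-type coupling of a flavan C4 cation with an arene: attack anti to the C3 oxygen and the C2 aryl group gives the 4β bond. C8 of the upper ring of 23, flanked by the ring oxygen, is the most nucleophilic and least hindered arene carbon; the lower unit has no free C8.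

Step 20
Reactants: 24 5,7,3',4',5'-penta-O-benzylepigallocatechin-(4β→8)-5,7,3',4',5'-penta-O-benzyl-3-O-[3,4,5-tris(benzyloxy)benzoyl]epigallocatechin-(4β→8)-3,5,7,3',4',5'-hexa-O-benzylepigallocatechin
Product: 25 epigallocatechin-(4β→8)-epigallocatechin 3-O-gallate-(4β→8)-epigallocatechin (CNP0278699.1)
Conditions: H2 (1 atm), Pd(OH)2 on carbon, THF/MeOH/H2O, rt; filtration under argon, lyophilisation
Reagents that add atoms: none
Why: Hydrogenolysis of the nineteen benzyl ethers under neutral conditions; the ester, the interflavan bonds and all eight stereocentres are not affected.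

## Compound list

1 | (−)-epigallocatechin, (2R,3R)-2-(3,4,5-trihydroxyphenyl)chromane-3,5,7-triol | O[C@@H]1Cc2c(O)cc(O)cc2O[C@@H]1c1cc(O)c(O)c(O)c1 | starting material
2 | 5,7,3',4',5'-penta-O-benzyl-(−)-epigallocatechin | O[C@@H]1Cc2c(OCc3ccccc3)cc(OCc3ccccc3)cc2O[C@@H]1c1cc(OCc2ccccc2)c(OCc2ccccc2)c(OCc2ccccc2)c1 | intermediate
3 | 4β-(2-ethoxyethoxy)-5,7,3',4',5'-penta-O-benzyl-(−)-epigallocatechin | CCOCCO[C@H]1c2c(OCc3ccccc3)cc(OCc3ccccc3)cc2O[C@H](c2cc(OCc3ccccc3)c(OCc3ccccc3)c(OCc3ccccc3)c2)[C@@H]1O | intermediate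
4 | 3-O-(tert-butyldimethylsilyl)-4β-(2-ethoxyethoxy)-5,7,3',4',5'-penta-O-benzyl-(−)-epigallocatechin | CCOCCO[C@H]1c2c(OCc3ccccc3)cc(OCc3ccccc3)cc2O[C@H](c2cc(OCc3ccccc3)c(OCc3ccccc3)c(OCc3ccccc3)c2)[C@@H]1O[Si](C)(C)C(C)(C)C | intermediate
5 | 3,4,5-tris(benzyloxy)benzaldehyde | O=Cc1cc(OCc2ccccc2)c(OCc2ccccc2)c(OCc2ccccc2)c1 | starting material
6 | rac-1-[3,4,5-tris(benzyloxy)phenyl]prop-2-en-1-ol | C=CC(O)c1cc(OCc2ccccc2)c(OCc2ccccc2)c(OCc2ccccc2)c1 | intermediate
7 | (S)-[(R)-oxiran-2-yl][3,4,5-tris(benzyloxy)phenyl]methanol | C1O[C@H]1[C@@H](O)c1cc(OCc2ccccc2)c(OCc2ccccc2)c(OCc2ccccc2)c1 | intermediate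
8 | triethyl{(S)-[(R)-oxiran-2-yl][3,4,5-tris(benzyloxy)phenyl]methoxy}silane | C1O[C@H]1[C@@H](O[Si](CC)(CC)CC)c1cc(OCc2ccccc2)c(OCc2ccccc2)c(OCc2ccccc2)c1 | intermediate
9 | (1S,2R)-1-(triethylsilyloxy)-1-[3,4,5-tris(benzyloxy)phenyl]hex-5-yn-2-ol | C#CCC[C@@H](O)[C@@H](O[Si](CC)(CC)CC)c1cc(OCc2ccccc2)c(OCc2ccccc2)c(OCc2ccccc2)c1 | intermediate
10 | {[(1S,2R)-2-(benzyloxy)-1-[3,4,5-tris(benzyloxy)phenyl]hex-5-yn-1-yl]oxy}triethylsilane | C#CCC[C@@H](OCc1ccccc1)[C@@H](O[Si](CC)(CC)CC)c1cc(OCc2ccccc2)c(OCc2ccccc2)c(OCc2ccccc2)c1 | intermediate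
11 | (6R,7S)-6-(benzyloxy)-N-methoxy-N-methyl-7-(triethylsilyloxy)-7-[3,4,5-tris(benzyloxy)phenyl]hept-2-ynamide | CON(C)C(=O)C#CCC[C@@H](OCc1ccccc1)[C@@H](O[Si](CC)(CC)CC)c1cc(OCc2ccccc2)c(OCc2ccccc2)c(OCc2ccccc2)c1 | intermediate
12 | (2E,6R,7S)-3,6-bis(benzyloxy)-N-methoxy-N-methyl-7-(triethylsilyloxy)-7-[3,4,5-tris(benzyloxy)phenyl]hept-2-enamide | CON(C)C(=O)/C=C(/OCc1ccccc1)CC[C@@H](OCc1ccccc1)[C@@H](O[Si](CC)(CC)CC)c1cc(OCc2ccccc2)c(OCc2ccccc2)c(OCc2ccccc2)c1 | intermediate
13 | methyl (4E,8R,9S)-5,8-bis(benzyloxy)-3-oxo-9-(triethylsilyloxy)-9-[3,4,5-tris(benzyloxy)phenyl]non-4-enoate | COC(=O)CC(=O)/C=C(/OCc1ccccc1)CC[C@@H](OCc1ccccc1)[C@@H](O[Si](CC)(CC)CC)c1cc(OCc2ccccc2)c(OCc2ccccc2)c(OCc2ccccc2)c1 | intermediate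
14 | methyl (4E,8R,9S)-5,8-bis(benzyloxy)-9-(triethylsilyloxy)-3-(trimethylsilyloxy)-9-[3,4,5-tris(benzyloxy)phenyl]nona-2,4-dienoate | COC(=O)C=C(O[Si](C)(C)C)/C=C(/OCc1ccccc1)CC[C@@H](OCc1ccccc1)[C@@H](O[Si](CC)(CC)CC)c1cc(OCc2ccccc2)c(OCc2ccccc2)c(OCc2ccccc2)c1 | intermediate (not isolated)
15 | methyl (4E,8R,9S)-5,8-bis(benzyloxy)-3-oxo-2-[5,7,3',4',5'-penta-O-benzyl-3-O-(tert-butyldimethylsilyl)epigallocatechin-4β-yl]-9-(triethylsilyloxy)-9-[3,4,5-tris(benzyloxy)phenyl]non-4-enoate, both C2 epimers | COC(=O)C(C(=O)/C=C(/OCc1ccccc1)CC[C@@H](OCc1ccccc1)[C@@H](O[Si](CC)(CC)CC)c1cc(OCc2ccccc2)c(OCc2ccccc2)c(OCc2ccccc2)c1)[C@H]1c2c(OCc3ccccc3)cc(OCc3ccccc3)cc2O[C@H](c2cc(OCc3ccccc3)c(OCc3ccccc3)c(OCc3ccccc3)c2)[C@@H]1O[Si](C)(C)C(C)(C)C | intermediate (precursor of the key step)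
16 | 5-(benzyloxy)-6-[(2R,3S)-2-(benzyloxy)-3-(triethylsilyloxy)-3-[3,4,5-tris(benzyloxy)phenyl]propyl]-2-[5,7,3',4',5'-penta-O-benzyl-3-O-(tert-butyldimethylsilyl)epigallocatechin-4β-yl]cyclohex-4-ene-1,3-dione | O=C1C(C[C@@H](OCc2ccccc2)[C@@H](O[Si](CC)(CC)CC)c2cc(OCc3ccccc3)c(OCc3ccccc3)c(OCc3ccccc3)c2)C(OCc2ccccc2)=CC(=O)C1[C@H]1c2c(OCc3ccccc3)cc(OCc3ccccc3)cc2O[C@H](c2cc(OCc3ccccc3)c(OCc3ccccc3)c(OCc3ccccc3)c2)[C@@H]1O[Si](C)(C)C(C)(C)C | intermediate (not isolated)
17 | 5-(benzyloxy)-4-[(2R,3S)-2-(benzyloxy)-3-(triethylsilyloxy)-3-[3,4,5-tris(benzyloxy)phenyl]propyl]-2-[5,7,3',4',5'-penta-O-benzyl-3-O-(tert-butyldimethylsilyl)epigallocatechin-4β-yl]benzene-1,3-diol | Oc1c(C[C@@H](OCc2ccccc2)[C@@H](O[Si](CC)(CC)CC)c2cc(OCc3ccccc3)c(OCc3ccccc3)c(OCc3ccccc3)c2)c(OCc2ccccc2)cc(O)c1[C@H]1c2c(OCc3ccccc3)cc(OCc3ccccc3)cc2O[C@H](c2cc(OCc3ccccc3)c(OCc3ccccc3)c(OCc3ccccc3)c2)[C@@H]1O[Si](C)(C)C(C)(C)C | intermediate (product of the key step)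
18 | 5-(benzyloxy)-4-[(2R,3S)-2-(benzyloxy)-3-hydroxy-3-[3,4,5-tris(benzyloxy)phenyl]propyl]-2-[5,7,3',4',5'-penta-O-benzyl-3-O-(tert-butyldimethylsilyl)epigallocatechin-4β-yl]benzene-1,3-diol | Oc1c(C[C@@H](OCc2ccccc2)[C@@H](O)c2cc(OCc3ccccc3)c(OCc3ccccc3)c(OCc3ccccc3)c2)c(OCc2ccccc2)cc(O)c1[C@H]1c2c(OCc3ccccc3)cc(OCc3ccccc3)cc2O[C@H](c2cc(OCc3ccccc3)c(OCc3ccccc3)c(OCc3ccccc3)c2)[C@@H]1O[Si](C)(C)C(C)(C)C | intermediate
19 | 3,5,3',4',5'-penta-O-benzyl-8-[5,7,3',4',5'-penta-O-benzyl-3-O-(tert-butyldimethylsilyl)epigallocatechin-4β-yl]epigallocatechin | CC(C)(C)[Si](C)(C)O[C@@H]1[C@@H](c2c(O)cc(OCc3ccccc3)c3c2O[C@H](c2cc(OCc4ccccc4)c(OCc4ccccc4)c(OCc4ccccc4)c2)[C@H](OCc2ccccc2)C3)c2c(OCc3ccccc3)cc(OCc3ccccc3)cc2O[C@@H]1c1cc(OCc2ccccc2)c(OCc2ccccc2)c(OCc2ccccc2)c1 | intermediate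
20 | 3,5,7,3',4',5'-hexa-O-benzyl-8-[5,7,3',4',5'-penta-O-benzyl-3-O-(tert-butyldimethylsilyl)epigallocatechin-4β-yl]epigallocatechin | CC(C)(C)[Si](C)(C)O[C@@H]1[C@@H](c2c(OCc3ccccc3)cc(OCc3ccccc3)c3c2O[C@H](c2cc(OCc4ccccc4)c(OCc4ccccc4)c(OCc4ccccc4)c2)[C@H](OCc2ccccc2)C3)c2c(OCc3ccccc3)cc(OCc3ccccc3)cc2O[C@@H]1c1cc(OCc2ccccc2)c(OCc2ccccc2)c(OCc2ccccc2)c1 | intermediate
21 | 3,5,7,3',4',5'-hexa-O-benzyl-8-[5,7,3',4',5'-penta-O-benzylepigallocatechin-4β-yl]epigallocatechin | O[C@@H]1[C@@H](c2c(OCc3ccccc3)cc(OCc3ccccc3)c3c2O[C@H](c2cc(OCc4ccccc4)c(OCc4ccccc4)c(OCc4ccccc4)c2)[C@H](OCc2ccccc2)C3)c2c(OCc3ccccc3)cc(OCc3ccccc3)cc2O[C@@H]1c1cc(OCc2ccccc2)c(OCc2ccccc2)c(OCc2ccccc2)c1 | intermediate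
22 | 3,4,5-tris(benzyloxy)benzoic acid | OC(=O)c1cc(OCc2ccccc2)c(OCc2ccccc2)c(OCc2ccccc2)c1 | starting material
23 | 3,5,7,3',4',5'-hexa-O-benzyl-8-{5,7,3',4',5'-penta-O-benzyl-3-O-[3,4,5-tris(benzyloxy)benzoyl]epigallocatechin-4β-yl}epigallocatechin | O=C(O[C@@H]1[C@@H](c2c(OCc3ccccc3)cc(OCc3ccccc3)c3c2O[C@H](c2cc(OCc4ccccc4)c(OCc4ccccc4)c(OCc4ccccc4)c2)[C@H](OCc2ccccc2)C3)c2c(OCc3ccccc3)cc(OCc3ccccc3)cc2O[C@@H]1c1cc(OCc2ccccc2)c(OCc2ccccc2)c(OCc2ccccc2)c1)c1cc(OCc2ccccc2)c(OCc2ccccc2)c(OCc2ccccc2)c1 | intermediate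
24 | 5,7,3',4',5'-penta-O-benzylepigallocatechin-(4β→8)-5,7,3',4',5'-penta-O-benzyl-3-O-[3,4,5-tris(benzyloxy)benzoyl]epigallocatechin-(4β→8)-3,5,7,3',4',5'-hexa-O-benzylepigallocatechin | O=C(O[C@@H]1[C@@H](c2c(OCc3ccccc3)cc(OCc3ccccc3)c3c2O[C@H](c2cc(OCc4ccccc4)c(OCc4ccccc4)c(OCc4ccccc4)c2)[C@H](OCc2ccccc2)C3)c2c(OCc3ccccc3)cc(OCc3ccccc3)c([C@H]3c4c(OCc5ccccc5)cc(OCc5ccccc5)cc4O[C@H](c4cc(OCc5ccccc5)c(OCc5ccccc5)c(OCc5ccccc5)c4)[C@@H]3O)c2O[C@@H]1c1cc(OCc2ccccc2)c(OCc2ccccc2)c(OCc2ccccc2)c1)c1cc(OCc2ccccc2)c(OCc2ccccc2)c(OCc2ccccc2)c1 | intermediate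
25 | epigallocatechin-(4β→8)-epigallocatechin 3-O-gallate-(4β→8)-epigallocatechin (CNP0278699.1) | O=C(O[C@@H]1[C@@H](c2c(O)cc(O)c3c2O[C@H](c2cc(O)c(O)c(O)c2)[C@H](O)C3)c2c(O)cc(O)c([C@H]3c4c(O)cc(O)cc4O[C@H](c4cc(O)c(O)c(O)c4)[C@@H]3O)c2O[C@@H]1c1cc(O)c(O)c(O)c1)c1cc(O)c(O)c(O)c1 | target

## Step count and least certain steps

Total step count: 20. Longest linear sequence: 17 steps (5 → 25, steps 4 to 20); the electrophile branch (1 → 4) has 3 steps.

**Step 13 (key step).** The second deprotonation may stay incomplete, and the γ-carbanion may add too slowly to an ester carbonyl that is deactivated by the neighbouring enolate. Intermolecular Claisen condensation or base-induced rearrangement of the enol benzyl ether could then take over. Within the plan the base can be changed to KN(SiMe3)2 or LiN(iPr)2. The fallback gives up the ring synthesis and uses the established cationic flavan coupling. It sets out from 2 and 4: 2 is benzylated on O3 (NaH, BnBr, DMF, 0 °C) to 3,5,7,3',4',5'-hexa-O-benzyl-(−)-epigallocatechin F1, and F1 in threefold excess is coupled with 4 (Me3SiOTf, CH2Cl2, −78 °C). The C4 cation should attack C8 of F1 from the β face and give 20 directly, where the route is rejoined.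

**Step 12.** Attack through C4 of the dienol ether may compete with the wanted attack through C2. The electrophile may condense with its own ring A, and the silyl triflate may cleave the triethylsilyl ether. The fallback separates the two events, sets out from 4 and 12 and returns at 15. First 4 is coupled with 1-methoxy-1-(trimethylsilyloxy)ethene (Me3SiOTf cat., CH2Cl2, −78 °C), a simple and highly nucleophilic ketene silyl acetal with only one reactive carbon, to give methyl 2-[5,7,3',4',5'-penta-O-benzyl-3-O-(tert-butyldimethylsilyl)epigallocatechin-4β-yl]acetate F2. The lithium enolate of F2 (LiN(iPr)2, THF, −78 °C) is then acylated by the Weinreb amide 12 to give 15.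

**Step 15.** The activated benzylic alcohol may ionise, because the para benzyloxy group stabilises the cation. That would erode the inversion and let the 2,3-trans isomer form, or lead to elimination towards the enol ether. The fallback makes the configuration of the carbinol carbon irrelevant, sets out from 18 and returns at 19. Selective benzylic oxidation (MnO2, CH2Cl2, rt) gives the aryl ketone 5-(benzyloxy)-4-[(2R)-2-(benzyloxy)-3-oxo-3-[3,4,5-tris(benzyloxy)phenyl]propyl]-2-[5,7,3',4',5'-penta-O-benzyl-3-O-(tert-butyldimethylsilyl)epigallocatechin-4β-yl]benzene-1,3-diol F3, which is in equilibrium with its cyclic hemiketal. Reductive etherification (Et3SiH, Me3SiOTf, CH2Cl2, −78 °C) then passes through the 2-aryl oxocarbenium ion. Hydride is expected to add trans to the pseudoaxial C3 benzyloxy group, which gives the 2,3-cis chroman 19.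

**Step 19.** The electrophile may condense with itself, because its own ring A is nucleophilic, and the cation may attack C6 of the upper unit or C6 of the lower unit of 23. The fallback uses a bromine-capped electrophile so that the coupling can be run with equimolar partners at low temperature; it sets out from 2 and 23 and returns at 25. Compound 2 is brominated at C8 (NBS, CH2Cl2, −78 °C) to 8-bromo-5,7,3',4',5'-penta-O-benzyl-(−)-epigallocatechin F4. F4 is oxidised (DDQ, 2-ethoxyethanol, CH2Cl2) to 8-bromo-4β-(2-ethoxyethoxy)-5,7,3',4',5'-penta-O-benzyl-(−)-epigallocatechin F5. F5 is coupled with 23 (Me3SiOTf, CH2Cl2, −78 °C) to the 8-bromo trimer F6. Hydrogenolysis (H2, Pd(OH)2 on carbon, Et3N, THF/MeOH/H2O) removes the bromine together with the benzyl groups and gives 25.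

## Further compounds

F1 | step 13 | 3,5,7,3',4',5'-hexa-O-benzyl-(−)-epigallocatechin | c1ccccc1CO[C@@H]1Cc2c(OCc3ccccc3)cc(OCc3ccccc3)cc2O[C@@H]1c1cc(OCc2ccccc2)c(OCc2ccccc2)c(OCc2ccccc2)c1
F2 | step 12 | methyl 2-[5,7,3',4',5'-penta-O-benzyl-3-O-(tert-butyldimethylsilyl)epigallocatechin-4β-yl]acetate | COC(=O)C[C@H]1c2c(OCc3ccccc3)cc(OCc3ccccc3)cc2O[C@H](c2cc(OCc3ccccc3)c(OCc3ccccc3)c(OCc3ccccc3)c2)[C@@H]1O[Si](C)(C)C(C)(C)C
F3 | step 15 | 5-(benzyloxy)-4-[(2R)-2-(benzyloxy)-3-oxo-3-[3,4,5-tris(benzyloxy)phenyl]propyl]-2-[5,7,3',4',5'-penta-O-benzyl-3-O-(tert-butyldimethylsilyl)epigallocatechin-4β-yl]benzene-1,3-diol | Oc1c(C[C@@H](OCc2ccccc2)C(=O)c2cc(OCc3ccccc3)c(OCc3ccccc3)c(OCc3ccccc3)c2)c(OCc2ccccc2)cc(O)c1[C@H]1c2c(OCc3ccccc3)cc(OCc3ccccc3)cc2O[C@H](c2cc(OCc3ccccc3)c(OCc3ccccc3)c(OCc3ccccc3)c2)[C@@H]1O[Si](C)(C)C(C)(C)C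
F4 | step 19 | 8-bromo-5,7,3',4',5'-penta-O-benzyl-(−)-epigallocatechin | O[C@@H]1Cc2c(OCc3ccccc3)cc(OCc3ccccc3)c(Br)c2O[C@@H]1c1cc(OCc2ccccc2)c(OCc2ccccc2)c(OCc2ccccc2)c1
F5 | step 19 | 8-bromo-4β-(2-ethoxyethoxy)-5,7,3',4',5'-penta-O-benzyl-(−)-epigallocatechin | CCOCCO[C@H]1c2c(OCc3ccccc3)cc(OCc3ccccc3)c(Br)c2O[C@H](c2cc(OCc3ccccc3)c(OCc3ccccc3)c(OCc3ccccc3)c2)[C@@H]1O
F6 | step 19 | 8-bromo-5,7,3',4',5'-penta-O-benzylepigallocatechin-(4β→8)-5,7,3',4',5'-penta-O-benzyl-3-O-[3,4,5-tris(benzyloxy)benzoyl]epigallocatechin-(4β→8)-3,5,7,3',4',5'-hexa-O-benzylepigallocatechin | O=C(O[C@@H]1[C@@H](c2c(OCc3ccccc3)cc(OCc3ccccc3)c3c2O[C@H](c2cc(OCc4ccccc4)c(OCc4ccccc4)c(OCc4ccccc4)c2)[C@H](OCc2ccccc2)C3)c2c(OCc3ccccc3)cc(OCc3ccccc3)c([C@H]3c4c(OCc5ccccc5)cc(OCc5ccccc5)c(Br)c4O[C@H](c4cc(OCc5ccccc5)c(OCc5ccccc5)c(OCc5ccccc5)c4)[C@@H]3O)c2O[C@@H]1c1cc(OCc2ccccc2)c(OCc2ccccc2)c(OCc2ccccc2)c1)c1cc(OCc2ccccc2)c(OCc2ccccc2)c(OCc2ccccc2)c1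
A1 | alternative 1 | [2-hydroxy-4,6-bis(benzyloxy)phenyl][3,5,7,3',4',5'-hexa-O-benzylepigallocatechin-8-yl]methanol | OC(c1c(O)cc(OCc2ccccc2)cc1OCc1ccccc1)c1c(OCc2ccccc2)cc(OCc2ccccc2)c2c1O[C@H](c1cc(OCc3ccccc3)c(OCc3ccccc3)c(OCc3ccccc3)c1)[C@H](OCc1ccccc1)C2
A2 | alternative 1 | 2-(4-methoxybenzyloxy)acetaldehyde | O=CCOCc1ccc(OC)cc1
A3 | alternative 1 | 3,4-trans-3-(4-methoxybenzyloxy)-4-(3,5,7,3',4',5'-hexa-O-benzylepigallocatechin-8-yl)-5,7-bis(benzyloxy)chroman-2-ol (lactol anomers) | c1ccccc1CO[C@@H]1Cc2c(OCc9ccccc9)cc(OCc9ccccc9)c([C@H]3c4c(OCc9ccccc9)cc(OCc9ccccc9)cc4OC(O)[C@@H]3OCc9ccc(OC)cc9)c2O[C@@H]1c1cc(OCc9ccccc9)c(OCc9ccccc9)c(OCc9ccccc9)c1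
A4 | alternative 2 | 3-(benzyloxy)-4-[(E)-3-[3,4,5-tris(benzyloxy)phenyl]prop-2-enyl]cyclobut-2-en-1-one | O=C1C=C(OCc2ccccc2)C1C/C=C/c1cc(OCc2ccccc2)c(OCc2ccccc2)c(OCc2ccccc2)c1
A5 | alternative 2 | 4β-[(triisopropylsilyloxy)ethynyl]-3,5,7,3',4',5'-hexa-O-benzylepigallocatechin | CC(C)[Si](C(C)C)(C(C)C)OC#C[C@H]1c2c(OCc3ccccc3)cc(OCc3ccccc3)cc2O[C@H](c2cc(OCc3ccccc3)c(OCc3ccccc3)c(OCc3ccccc3)c2)[C@@H]1OCc1ccccc1
A6 | alternative 2 | 3-(benzyloxy)-2-[(E)-3-[3,4,5-tris(benzyloxy)phenyl]prop-2-enyl]-5-(triisopropylsilyloxy)-6-(3,5,7,3',4',5'-hexa-O-benzylepigallocatechin-4β-yl)phenol | Oc1c(C/C=C/c2cc(OCc9ccccc9)c(OCc9ccccc9)c(OCc9ccccc9)c2)c(OCc9ccccc9)cc(O[Si](C(C)C)(C(C)C)C(C)C)c1[C@H]3c4c(OCc9ccccc9)cc(OCc9ccccc9)cc4O[C@H](c4cc(OCc9ccccc9)c(OCc9ccccc9)c(OCc9ccccc9)c4)[C@@H]3OCc9ccccc9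
A7 | alternative 3 | 2-(hydroxymethyl)-3,5-bis(benzyloxy)-6-{5,7,3',4',5'-penta-O-benzyl-3-O-[3,4,5-tris(benzyloxy)benzoyl]epigallocatechin-4β-yl}phenol | OCc1c(OCc2ccccc2)cc(OCc2ccccc2)c(c1O)[C@H]1c2c(OCc3ccccc3)cc(OCc3ccccc3)cc2O[C@H](c2cc(OCc3ccccc3)c(OCc3ccccc3)c(OCc3ccccc3)c2)[C@@H]1OC(=O)c1cc(OCc2ccccc2)c(OCc2ccccc2)c(OCc2ccccc2)c1
A8 | alternative 3 | (Z)-4,4,5,5-tetramethyl-2-{2-[3,4,5-tris(benzyloxy)phenyl]ethenyl}-1,3,2-dioxaborolane | CC1(C)OB(/C=C\c2cc(OCc3ccccc3)c(OCc3ccccc3)c(OCc3ccccc3)c2)OC1(C)C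
A9 | alternative 3 | M–B dimer with a pinacolboryl group in place of the C3 oxygen of the lower unit, 2,3-cis | CC1(C)OB(OC1(C)C)[C@@H]1Cc2c(OCc9ccccc9)cc(OCc9ccccc9)c([C@H]3c4c(OCc9ccccc9)cc(OCc9ccccc9)cc4O[C@H](c4cc(OCc9ccccc9)c(OCc9ccccc9)c(OCc9ccccc9)c4)[C@@H]3OC(=O)c3cc(OCc9ccccc9)c(OCc9ccccc9)c(OCc9ccccc9)c3)c2O[C@@H]1c1cc(OCc9ccccc9)c(OCc9ccccc9)c(OCc9ccccc9)c1
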